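# Proposed total synthesis of astepyrazinoxide (21)

## Analysis of the target

Astepyrazinoxide (21) is a 1-hydroxypyrazin-2(1H)-one in which every ring carbon is substituted. C2 is the carbonyl, C3 carries a methyl group, C5 a methoxy group, and C6 a methylene bridge to C3' of an indole that bears a prenyl group at C7'. The molecule has no stereocentre and no stereogenic double bond, so any centre made on the way may be left uncontrolled as long as it is erased later. The sensitive groups are the cyclic hydroxamic acid N1–OH (reducible N–O bond, metal chelation), the free indole N1'–H, the acid- and electrophile-sensitive trisubstituted alkene next to that nitrogen, and the acid-labile lactim ether at C5. The difficulty lies in the core: N1 must carry oxygen while bonded to the C2 carbonyl and to the fully substituted C6, and the two carbonyl-level carbons must be told apart, C2 staying a hydroxamate carbonyl and C5 becoming an O-methyl imidate. Formally the ring is a dehydrogenated, O-methylated 2,5-dioxopiperazine, and N4, C3 (with its methyl) and C2 form an alanine unit. The strategy rests on the C5–C6 bond: C5 is at the acyl level and C6, bonded to N1, is an iminium carbon in its natural polarity, so both are electrophiles. An isocyanide carbon reverses the polarity of C5, and if it is the isocyanide of alanine, the carboxylate for the N1–C2 bond comes with it.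

## Retrosynthetic reasoning

**O–allyl bond of 20.** The N1–OH group of 21 is unmasked last, from the O-allyl ether 20. An allyl ether is chosen because a zerovalent palladium catalyst removes it under neutral conditions. A benzyl ether would need hydrogenolysis (N–O bond and prenyl alkene at risk), and an acid-labile group would endanger the lactim ether and the prenyl group.

**C3–H and C6–H of 17.** The pyrazinone 20 is traced to the 3,6-dihydropyrazinone 17 by adding hydrogen back at C3 and C6. Forward, C3–H (flanked by the C2 carbonyl and N4=C5) is the most acidic C–H. Its anion (dianion 18, because the indole N–H is deprotonated first) is halogenated to 19, and hydrogen halide is then lost across C3 and C6 with aromatisation as the driving force.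

**O–CH3 bond of 17.** The lactim ether 17 comes from the dioxopiperazine 16. The cut is made here because 16 has only one N–H amide, N4–C5. N1 already carries its oxygen, so only C5 can form a neutral imidate on O-alkylation, and the C2/C5 problem is solved by the way the ring is built.

**C5–C6 and N1–C2 of 16.** Both bonds are cut at once, giving the O-allyl oxime ether 9 and the racemic isocyano carboxylate 13.
- Cutting N1–C6 instead would need a weakly nucleophilic hydroxamate nitrogen to attack a carbon electrophile.
- Cutting only an amide bond would require a preformed N-alkoxy amino acid.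
- Forward, the isocyanide carbon adds to the Lewis-acid-activated C=N of 9, and the nitrilium ion is captured by its own carboxylate as the oxazolone 14.
- The oxazolone cannot hand its acyl group directly to N1, because the geometry would be bridged. A relay nucleophile therefore opens it to the active ester 15, which N1 attacks to close the six-membered ring.
- The gain is one ring and two skeletal bonds in one operation from two small pieces. The two new centres need no control.

**C=N of 9, and the indole side chain.** The oxime ether 9 is cut at C=N into O-allylhydroxylamine hydrochloride 7 and the aldehyde 8. Compound 8 is unstable, so it is made by oxidation of the tryptophol 6 and condensed without isolation. Compound 6 is cut at the C3'–CH2 bond: hydroxyethylation of the N-magnesio derivative 5 of 7-prenylindole 4. Compound 4 is cut at C7'–CH2 into 7-bromoindole 1 and prenyl bromide 2, joined through the organozinc 3 by a cross-coupling that must deliver the linear allyl isomer.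

**Isocyanide branch.** The salt 13 comes from the ester 12 by saponification, 12 from the formamide 11 by dehydration, and 11 from DL-alanine methyl ester hydrochloride 10. The salt is used because its α-hydrogen is not acidic, which shuts off the α-deprotonation chemistry of isocyano esters.

## Alternatives that were turned down

**Alternative 1: indole ring formed last by heteroannulation.**
- Disconnection: the pyrrole ring of the indole is cut at C3a'–C3' and N1'–C2'. The pieces are the bromoaniline A1 and the silyl alkyne A2, which already carries the O-protected pyrazinone.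
- Key step: a palladium catalyst with a bulky phosphine and a carbonate base carbopalladates the alkyne and closes the ring to the 2'-silyl indole A3, the silyl group steering itself to C2'.
- For it: it is convergent and regiochemically reliable, and the indole does not exist while the pyrazinone is oxidised and methylated. That is a real advantage over the chosen route, where the free indole must survive steps 8 and 9.
- Against it: the hard part (the N-oxygenated, fully substituted pyrazinone with C2 and C5 differentiated) stays unsolved inside A2, which needs a synthesis of its own. A1 is not commercial. After the annulation the silyl and 4-methoxybenzyl groups must both come off, the latter under acidic or oxidative conditions that the prenyl alkene and the indole tolerate poorly.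
- Comparison: more steps in total. The chosen route builds the core in one step and takes the indole from commercial 1.

**Alternative 2: benzene ring of the indole from a furan.**
- Disconnection: the carbocycle is cut at C7a'–C3a' and C5'–C4', leading to the amidofuran A4.
- Key step: on heating, the tethered alkene adds across the furan, the oxygen bridge opens and water is lost, giving the N-Boc indoline A5.
- For it: the prenyl group is placed at C7' by construction, and no metal is needed.
- Against it: A5 is only a protected, reduced form of 4, which is one step from 1. A4 needs several steps, and a dehydrogenation and a deprotection follow the key step. Nothing of the pyrazinone problem is addressed.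
- Comparison: longer, and the key step is spent on the easy half of the molecule.

**Alternative 3: ring closure at N1–C6 by condensation.**
- Disconnection: N1–C6, leading to the open keto amide A6 (an indolylpyruvamide of alanine O-allyl hydroxamate).
- Key step: under mild acid with removal of water, the hydroxamate N–H adds to the ketone and dehydrates to the 6-ylidene dioxopiperazine A7.
- For it: each step is of a known type. A7 is already at the oxidation level of the pyrazinone, since after O-methylation the exocyclic alkene is a tautomer of the aromatic ring, so no oxidant is needed. On this point it is stronger than the chosen route, which needs step 9.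
- Against it: A6 requires an indol-3-ylpyruvic acid derivative, which is strongly enolised and unstable, and a linear assembly. The hydroxamate nitrogen is a weak nucleophile toward a largely enolised ketone, so the closure may need acid that threatens the prenyl group. The (S) centre is made only to be destroyed.
- Comparison: similar or higher step count and fully linear. The chosen route is convergent and forms two bonds and the ring in one operation, at the price of concentrating the risk in that step.

Key step: step 7

Remark on the chemistry: since 21 has no stereocentre, racemic 13, an E/Z mixture of 9 and a diastereomer mixture of 16 are carried forward without separation.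

## Route

Step 1
Reactants: 1 7-bromo-1H-indole; 2 prenyl bromide (1-bromo-3-methylbut-2-ene)
Product: 4 7-(3-methylbut-2-en-1-yl)-1H-indole, via prenylzinc bromide 3 (not isolated)
Conditions: 2, Zn dust, LiCl, THF, 0 °C; then 1, Pd(OAc)2 (2 mol %), CPhos (4 mol %), 3 (2.2 equiv), THF, rt
Reagents that add atoms: none
Why: Negishi cross-coupling; zinc inserts into the allylic C–Br bond, and with the bulky biarylphosphine reductive elimination should occur from the σ-allyl palladium at its unsubstituted terminus, giving the linear prenyl and not the reverse-prenyl product; the excess of 3 allows for the indole N–H.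

Step 2
Reactants: 4 7-(3-methylbut-2-en-1-yl)-1H-indole
Product: 6 2-[7-(3-methylbut-2-en-1-yl)-1H-indol-3-yl]ethan-1-ol, via indolylmagnesium bromide 5 (not isolated)
Conditions: EtMgBr, Et2O, 0 °C to rt; ethylene oxide (THF solution), 0 °C to rt; aq NH4Cl
Reagents that add atoms: ethylene oxide, C1CO1
Why: Epoxide opening by an indolylmagnesium halide; the covalent N–Mg bond leaves C3' as the nucleophilic site and the metal activates the epoxide, so hydroxyethylation should occur at C3', after which the 3H-indole tautomerises back.

Step 3
Reactants: 6 2-[7-(3-methylbut-2-en-1-yl)-1H-indol-3-yl]ethan-1-ol; 7 O-allylhydroxylamine hydrochloride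
Product: 9 (E)-2-[7-(3-methylbut-2-en-1-yl)-1H-indol-3-yl]acetaldehyde O-allyl oxime, via indol-3-ylacetaldehyde 8 (not isolated)
Conditions: SO3·pyridine, Et3N, DMSO–CH2Cl2, 0 °C; then 7, 0 °C to rt
Reagents that add atoms: none
Why: Parikh–Doering oxidation, mild enough for the indole and the alkene, followed by oxime ether condensation in the same flask so that the self-condensing aldehyde 8 is never concentrated; the E isomer should predominate, and both isomers lead to the same zinc-bound iminium in step 7.

Step 4
Reactants: 10 DL-alanine methyl ester hydrochloride
Product: 11 methyl N-formyl-DL-alaninate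
Conditions: HCO2Et, Et3N, reflux
Reagents that add atoms: ethyl formate, CCOC=O
Why: N-Formylation by aminolysis of ethyl formate by the amine that Et3N sets free; the methyl ester does not react.

Step 5
Reactants: 11 methyl N-formyl-DL-alaninate
Product: 12 methyl 2-isocyanopropanoate (racemic)
Conditions: POCl3, Et3N, CH2Cl2, −20 to 0 °C
Reagents that add atoms: none
Why: Dehydration of a formamide to an isocyanide with POCl3 and a tertiary amine (Ugi isocyanide synthesis); the ester is untouched.

Step 6
Reactants: 12 methyl 2-isocyanopropanoate
Product: 13 potassium 2-isocyanopropanoate (racemic)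
Conditions: KOH, EtOH, 0 °C to rt
Reagents that add atoms: potassium hydroxide, [K+].[OH-]
Why: Saponification; isocyanides are stable to base, the salt should precipitate from ethanol, and it is used as such because the free α-isocyano acid is not stable.

Step 7
Reactants: 9 (E)-2-[7-(3-methylbut-2-en-1-yl)-1H-indol-3-yl]acetaldehyde O-allyl oxime; 13 potassium 2-isocyanopropanoate
Product: 16 1-(allyloxy)-3-methyl-6-{[7-(3-methylbut-2-en-1-yl)-1H-indol-3-yl]methyl}piperazine-2,5-dione (racemic cis/trans mixture), via oxazol-5(4H)-one 14 (not isolated), via OAt ester 15 (not isolated)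
Conditions: ZnCl2 (1.5 equiv), THF, 0 °C to rt; then HOAt (1.2 equiv), i-Pr2NEt, THF (dilute), 40 °C; aq NH4Cl
Reagents that add atoms: none
Why: Proposed new method: ZnCl2 binds the oxime nitrogen of 9 and makes C6 an N-alkoxyiminium carbon, to which the isocyanide carbon of 13 adds (C5–C6), and the nitrilium ion is captured by its own carboxylate in a 5-endo-dig closure to the oxazolone 14. The alkoxyamine nitrogen cannot attack the oxazolone carbonyl directly, because the tetrahedral intermediate would be a 7-oxa-2,5-diazabicyclo[2.2.1]hept-1-ene with its C=N bond at a bridgehead, so the acyl transfer is relayed: 1-hydroxy-7-azabenzotriazole (HOAt) opens 14 to the active ester 15, as oxazolones do in peptide coupling, and N1 then attacks C2 in a 6-exo-trig closure that forms the dioxopiperazine ring (N1–C2). The closest known reaction types are the ZnCl2-promoted Ugi reaction of O-alkyl oxime ethers to N-alkoxy peptides, Ugi reactions of α-amino acids in which a cyclic adduct that cannot rearrange is opened by an external nucleophile, and the acylation of N,O-dialkylhydroxylamines by OAt esters. C6 is set by unselective attack on a planar iminium carbon and C3 is racemic and epimerisable through 14, so a mixture of diastereomers is expected; both centres become sp2 in step 9. The step needs attack by the isocyanide carbon rather than α-deprotonation, which the carboxylate salt secures because its α-hydrogen is not acidic. It also needs capture of the nitrilium ion within the molecule, which the five-membered closure secures, and ring closure rather than chain growth, which the six-membered transition state and dilution in the second stage favour.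

Step 8
Reactants: 16 1-(allyloxy)-3-methyl-6-{[7-(3-methylbut-2-en-1-yl)-1H-indol-3-yl]methyl}piperazine-2,5-dione
Product: 17 1-(allyloxy)-5-methoxy-3-methyl-6-{[7-(3-methylbut-2-en-1-yl)-1H-indol-3-yl]methyl}-3,6-dihydropyrazin-2(1H)-one
Conditions: Me3OBF4 (1.5 equiv), Na2CO3, CH2Cl2, rt
Reagents that add atoms: trimethyloxonium tetrafluoroborate, C[O+](C)C.F[B-](F)(F)F
Why: O-Alkylation of a secondary lactam with a Meerwein salt; only the N4–H amide can lose a proton to give a neutral imidate, whereas the N-alkoxy amide at C2 is a weaker donor and its O-alkylation would revert on work-up; solid Na2CO3 takes up HBF4 and so protects the prenyl alkene and the lactim ether.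

Step 9
Reactants: 17 1-(allyloxy)-5-methoxy-3-methyl-6-{[7-(3-methylbut-2-en-1-yl)-1H-indol-3-yl]methyl}-3,6-dihydropyrazin-2(1H)-one
Product: 20 1-(allyloxy)-5-methoxy-3-methyl-6-{[7-(3-methylbut-2-en-1-yl)-1H-indol-3-yl]methyl}pyrazin-2(1H)-one, via dilithio dianion 18 (not isolated), via 3-iodo lactim ether 19 (not isolated)
Conditions: LiN(SiMe3)2 (2.1 equiv), THF, −78 °C; I2 (1.0 equiv), −78 to 0 °C
Reagents that add atoms: none
Why: Enolate halogenation followed by dehydrohalogenation: the first equivalent of base removes the indole N–H and the second removes C3–H (α to the C2 carbonyl and to N4=C5), and this more basic carbanion is where iodine should attack. The tertiary iodide 19 ionises with help from the lactim ether π system and gives up the C6 proton to the indolide, so hydrogen iodide leaves across C3 and C6 and the aromatic pyrazinone forms; iodine that first reaches the indole nitrogen is still an iodine donor to the carbanion, and aromatisation is the irreversible sink.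

Step 10
Reactants: 20 1-(allyloxy)-5-methoxy-3-methyl-6-{[7-(3-methylbut-2-en-1-yl)-1H-indol-3-yl]methyl}pyrazin-2(1H)-one
Product: 21 astepyrazinoxide, 1-hydroxy-5-methoxy-3-methyl-6-{[7-(3-methylbut-2-en-1-yl)-1H-indol-3-yl]methyl}pyrazin-2(1H)-one
Conditions: Pd(PPh3)4 (5 mol %), morpholine, THF, rt
Reagents that add atoms: none
Why: Tsuji–Trost-type deallylation; zerovalent palladium ionises the N–O–allyl ether because the pyrazinone N-oxide anion is a good leaving group, and morpholine traps the π-allyl complex; the prenyl group is not an allylic ether and the N–O bond is not reduced.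

## Compound list

1 | 7-bromo-1H-indole | Brc1cccc2cc[nH]c12 | starting material
2 | prenyl bromide (1-bromo-3-methylbut-2-ene) | CC(C)=CCBr | starting material
3 | prenylzinc bromide | CC(C)=CC[Zn]Br | intermediate
4 | 7-(3-methylbut-2-en-1-yl)-1H-indole | CC(C)=CCc1cccc2cc[nH]c12 | intermediate
5 | [7-(3-methylbut-2-en-1-yl)indol-1-yl]magnesium bromide | CC(C)=CCc1cccc2ccn([Mg]Br)c12 | intermediate
6 | 2-[7-(3-methylbut-2-en-1-yl)-1H-indol-3-yl]ethan-1-ol | OCCc1c[nH]c2c(CC=C(C)C)cccc12 | intermediate
7 | O-allylhydroxylamine hydrochloride | C=CCON.Cl | starting material
8 | 2-[7-(3-methylbut-2-en-1-yl)-1H-indol-3-yl]acetaldehyde | O=CCc1c[nH]c2c(CC=C(C)C)cccc12 | intermediate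
9 | (E)-2-[7-(3-methylbut-2-en-1-yl)-1H-indol-3-yl]acetaldehyde O-allyl oxime (E drawn; some Z isomer expected) | C=CCO/N=C/Cc1c[nH]c2c(CC=C(C)C)cccc12 | intermediate
10 | DL-alanine methyl ester hydrochloride | COC(=O)C(C)N.Cl | starting material
11 | methyl N-formyl-DL-alaninate | COC(=O)C(C)NC=O | intermediate
12 | methyl 2-isocyanopropanoate (racemic) | COC(=O)C(C)[N+]#[C-] | intermediate
13 | potassium 2-isocyanopropanoate (racemic) | [C-]#[N+]C(C)C(=O)[O-].[K+] | intermediate
14 | 2-{1-[(allyloxy)amino]-2-[7-(3-methylbut-2-en-1-yl)-1H-indol-3-yl]ethyl}-4-methyl-1,3-oxazol-5(4H)-one (mixture of diastereomers) | C=CCONC(Cc1c[nH]c2c(CC=C(C)C)cccc12)C1=NC(C)C(=O)O1 | intermediate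
15 | 3H-[1,2,3]triazolo[4,5-b]pyridin-3-yl N-{2-[(allyloxy)amino]-3-[7-(3-methylbut-2-en-1-yl)-1H-indol-3-yl]propanoyl}alaninate (mixture of diastereomers) | C=CCONC(Cc1c[nH]c2c(CC=C(C)C)cccc12)C(=O)NC(C)C(=O)On1nnc2cccnc12 | intermediate
16 | 1-(allyloxy)-3-methyl-6-{[7-(3-methylbut-2-en-1-yl)-1H-indol-3-yl]methyl}piperazine-2,5-dione (racemic cis/trans mixture) | C=CCON1C(=O)C(C)NC(=O)C1Cc1c[nH]c2c(CC=C(C)C)cccc12 | intermediate
17 | 1-(allyloxy)-5-methoxy-3-methyl-6-{[7-(3-methylbut-2-en-1-yl)-1H-indol-3-yl]methyl}-3,6-dihydropyrazin-2(1H)-one (mixture of diastereomers) | C=CCON1C(=O)C(C)N=C(OC)C1Cc1c[nH]c2c(CC=C(C)C)cccc12 | intermediate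
18 | dilithium salt of 17 (indol-1-ide and C3 carbanion) | C=CCON1C(=O)[C-](C)N=C(OC)C1Cc1c[n-]c2c(CC=C(C)C)cccc12.[Li+].[Li+] | intermediate
19 | 1-(allyloxy)-3-iodo-5-methoxy-3-methyl-6-{[7-(3-methylbut-2-en-1-yl)indol-3-yl]methyl}-3,6-dihydropyrazin-2(1H)-one, lithium indol-1-ide | C=CCON1C(=O)C(C)(I)N=C(OC)C1Cc1c[n-]c2c(CC=C(C)C)cccc12.[Li+] | intermediate
20 | 1-(allyloxy)-5-methoxy-3-methyl-6-{[7-(3-methylbut-2-en-1-yl)-1H-indol-3-yl]methyl}pyrazin-2(1H)-one | C=CCOn1c(Cc2c[nH]c3c(CC=C(C)C)cccc23)c(OC)nc(C)c1=O | intermediate
21 | astepyrazinoxide | COc1nc(C)c(=O)n(O)c1Cc1c[nH]c2c(CC=C(C)C)cccc12 | target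

## Step count and risk

Total step count: 10. Longest linear sequence: 7 steps (steps 1, 2, 3, 7, 8, 9, 10, from 1); the isocyanide branch (steps 4 to 6) joins at step 7.

**Step 7 (key step).**
- What may go wrong: the isocyanide salt may be consumed by Lewis-acid-induced self-condensation faster than it adds to the weakly electrophilic oxime ether. The acyl transfer may also run between molecules and give oligomers, or stop at the opened acid after work-up.
- Fallback (known chemistry), from 9 and 12 back to 16: the ZnCl2-promoted Ugi reaction of the oxime ether 9 with the isocyano ester 12 and formic acid in THF. Here the open-chain imidate anhydride can rearrange by the ordinary Mumm transfer, which should give methyl N-{2-[(allyloxy)(formyl)amino]-3-[7-(3-methylbut-2-en-1-yl)-1H-indol-3-yl]propanoyl}alaninate F1.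
- Methanolysis of the labile N-alkoxy formamide with K2CO3 in MeOH should then give methyl N-{2-[(allyloxy)amino]-3-[7-(3-methylbut-2-en-1-yl)-1H-indol-3-yl]propanoyl}alaninate F2.
- Heating F2 with 2-hydroxypyridine in toluene should close the dipeptide ester to 16.

**Step 9.**
- What may go wrong: iodination at the indole (nitrogen or C2'), or iodine-induced addition of N1' to the neighbouring prenyl alkene, in competition with C3 iodination. Excess base may also fragment the N–O–allyl unit.
- Fallback, from 17 back to 20: DDQ in dioxane at 0 °C abstracts hydride from the indol-3-ylmethyl position, the known behaviour of 3-alkylindoles and of tryptophan-derived lactim ethers. This should give 1-(allyloxy)-5-methoxy-3-methyl-6-{[7-(3-methylbut-2-en-1-yl)-1H-indol-3-yl]methylidene}-3,6-dihydropyrazin-2(1H)-one F3.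
- Catalytic DBU in THF should then move the C3 hydrogen to the exocyclic carbon and give the aromatic 20, with no strong base or halogen.

**Step 8.**
- What may go wrong: methylation at the wrong site (hydroxamate carbonyl oxygen, leading to ring opening on work-up, or the indole). If the buffer fails, acid-induced addition of the indole N–H to the prenyl alkene is also possible.
- Fallback, from 16 back to 17: the amide is made the electrophile instead. PPh3 and CCl4 in MeCN should convert the secondary lactam into the imidoyl chloride 1-(allyloxy)-5-chloro-3-methyl-6-{[7-(3-methylbut-2-en-1-yl)-1H-indol-3-yl]methyl}-3,6-dihydropyrazin-2(1H)-one F4. The N-alkoxy amide cannot form such a chloride.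
- NaOMe in MeOH at 0 °C should then give 17.

**Step 3.**
- What may go wrong: self-condensation and polymerisation of the indol-3-ylacetaldehyde 8 before the alkoxyamine captures it.
- Fallback, from 4 back to 9, avoiding 6 and 8: 2-chloroacetaldehyde oxime with Na2CO3 in CH2Cl2 generates nitrosoethene F5 in the flask. Indole 4 should add to it at C3' (conjugate addition of indoles to nitrosoalkenes) to give 2-[7-(3-methylbut-2-en-1-yl)-1H-indol-3-yl]acetaldehyde oxime F6.
- Mitsunobu O-allylation of F6 (allyl alcohol, PPh3, diisopropyl azodicarboxylate, THF) should give 9. The indole N–H is not acidic enough to take part.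

## Further compounds

F1 | step 7 | methyl N-{2-[(allyloxy)(formyl)amino]-3-[7-(3-methylbut-2-en-1-yl)-1H-indol-3-yl]propanoyl}alaninate (mixture of diastereomers) | C=CCON(C=O)C(Cc1c[nH]c2c(CC=C(C)C)cccc12)C(=O)NC(C)C(=O)OC
F2 | step 7 | methyl N-{2-[(allyloxy)amino]-3-[7-(3-methylbut-2-en-1-yl)-1H-indol-3-yl]propanoyl}alaninate (mixture of diastereomers) | C=CCONC(Cc1c[nH]c2c(CC=C(C)C)cccc12)C(=O)NC(C)C(=O)OC
F3 | step 9 | 1-(allyloxy)-5-methoxy-3-methyl-6-{[7-(3-methylbut-2-en-1-yl)-1H-indol-3-yl]methylidene}-3,6-dihydropyrazin-2(1H)-one (alkene geometry not defined) | C=CCON1C(=O)C(C)N=C(OC)C1=Cc1c[nH]c2c(CC=C(C)C)cccc12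
F4 | step 8 | 1-(allyloxy)-5-chloro-3-methyl-6-{[7-(3-methylbut-2-en-1-yl)-1H-indol-3-yl]methyl}-3,6-dihydropyrazin-2(1H)-one (mixture of diastereomers) | C=CCON1C(=O)C(C)N=C(Cl)C1Cc1c[nH]c2c(CC=C(C)C)cccc12
F5 | step 3 | nitrosoethene | C=CN=O
F6 | step 3 | 2-[7-(3-methylbut-2-en-1-yl)-1H-indol-3-yl]acetaldehyde oxime (E/Z mixture) | ON=CCc1c[nH]c2c(CC=C(C)C)cccc12
A1 | alternative 1 | 2-bromo-6-(3-methylbut-2-en-1-yl)aniline | Nc1c(Br)cccc1CC=C(C)C
A2 | alternative 1 | 5-methoxy-1-[(4-methoxybenzyl)oxy]-3-methyl-6-[3-(triethylsilyl)prop-2-yn-1-yl]pyrazin-2(1H)-one | COc1nc(C)c(=O)n(OCc2ccc(OC)cc2)c1CC#C[Si](CC)(CC)CC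
A3 | alternative 1 | 5-methoxy-1-[(4-methoxybenzyl)oxy]-3-methyl-6-{[7-(3-methylbut-2-en-1-yl)-2-(triethylsilyl)-1H-indol-3-yl]methyl}pyrazin-2(1H)-one | COc1nc(C)c(=O)n(OCc2ccc(OC)cc2)c1Cc1c([Si](CC)(CC)CC)[nH]c2c(CC=C(C)C)cccc12
A4 | alternative 2 | tert-butyl (but-3-en-1-yl)[3-(3-methylbut-2-en-1-yl)furan-2-yl]carbamate | C=CCCN(C(=O)OC(C)(C)C)c1occc1CC=C(C)C
A5 | alternative 2 | tert-butyl 7-(3-methylbut-2-en-1-yl)indoline-1-carboxylate | CC(C)=CCc1cccc2c1N(C(=O)OC(C)(C)C)CC2
A6 | alternative 3 | (S)-N-(allyloxy)-2-{3-[7-(3-methylbut-2-en-1-yl)-1H-indol-3-yl]-2-oxopropanamido}propanamide | C=CCONC(=O)[C@H](C)NC(=O)C(=O)Cc1c[nH]c2c(CC=C(C)C)cccc12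
A7 | alternative 3 | (3S,6Z)-1-(allyloxy)-3-methyl-6-{[7-(3-methylbut-2-en-1-yl)-1H-indol-3-yl]methylidene}piperazine-2,5-dione | C=CCON1C(=O)[C@H](C)NC(=O)/C1=C/c1c[nH]c2c(CC=C(C)C)cccc12
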